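**Retrosynthetic overview**

1. The target is reached by debenzylation and lactol reduction of lactol 27. The upper pyran ring of 27 (C3–C4 and O1–C2, 3,4-trans) comes from an amine-catalysed annulation of the o-quinone methide of benzhydrol 19 with arylacetaldehyde 25.
2. Benzhydrol 19 comes from the aryllithium of bromide 15 and 4-(benzyloxy)-2-hydroxybenzaldehyde 16, so the arene–C4 bond is fixed by the position of the bromine.
3. Bromide 15 comes from chromanol 14, which is assembled in one operation from resorcinol 11 and 2-arylacrolein 10: Friedel–Crafts conjugate addition (C4–C4a), enantioselective protonation (C3) and lactolisation (O1–C2), with the lactol hydroxyl removed in the same operation by ionic hydrogenation.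
4. Enabling feature: ring A of the lower chromane is a resorcinol (O1 and the 7-OH are meta, so C4a is ortho to O1 and para to the 7-OH). C2–C3–C4 is a three-carbon unit with two CH2 ends and the aryl group plus one H on C3, which is the skeleton of a 2-arylacrolein (C4 = β-carbon, C2 = carbonyl carbon).
5. Ring order: lower pyran ring (step 6), then upper pyran ring (step 12). Acrolein 10 comes from 2-bromo-3-methoxybenzaldehyde 1 by meta C–H borylation/oxidation, one-carbon homologation and α-methylenation.

Key step: step 6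

Assumption: the sense of induction of the two chiral amine catalysts (steps 6 and 12) is assigned from the usual transition-state models. Both catalysts are available in either enantiomeric form, so a reversed sense would be corrected by exchanging the catalyst enantiomer without changing the route.

Remark: chromane numbering (O1, C2, C3, C4, C4a–C8a) is used. "Lower" means the 3-arylchromane without a C4 substituent, "upper" the 3,4-diarylchromane.

**Route**

Step 1
Reactants: 1 2-bromo-3-methoxybenzaldehyde
Product: 2 2-bromo-1-(dimethoxymethyl)-3-methoxybenzene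
Conditions: HC(OMe)3, p-TsOH·H2O (cat.), MeOH, rt
Reagents that add atoms: trimethyl orthoformate, COC(OC)OC
Why: Acid-catalysed acetalisation masks the aldehyde, which would not tolerate the borylation, and the orthoformate drives the equilibrium by consuming water.

Step 2
Reactants: 2 2-bromo-1-(dimethoxymethyl)-3-methoxybenzene
Product: 4 4-bromo-3-(dimethoxymethyl)-5-methoxyphenol, via aryl boronate 3 (not isolated)
Conditions: [Ir(OMe)(cod)]2 (1.5 mol %), 4,4'-di-tert-butyl-2,2'-bipyridine (3 mol %), B2pin2, THF, 70 °C; then aq. NaOH, 30% H2O2, 0 °C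
Reagents that add atoms: bis(pinacolato)diboron, CC1(C)OB(OC1(C)C)B1OC(C)(C)C(C)(C)O1 (boron and pinacol of intermediate 3 only); hydrogen peroxide, OO (phenol oxygen of 4)
Why: Iridium-catalysed arene C–H borylation is sterically controlled, and in this 1,2,3-trisubstituted benzene only C5 (para to bromine) has no ortho substituent, so the boronate and then, by oxidation of the C–B bond with basic peroxide, the phenol should form at that carbon alone while the C–Br bond and the acetal stay intact.

Step 3
Reactants: 4 4-bromo-3-(dimethoxymethyl)-5-methoxyphenol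
Product: 6 5-(benzyloxy)-2-bromo-3-methoxybenzaldehyde, via benzyl ether acetal 5 (not isolated)
Conditions: BnBr, K2CO3, DMF, rt; then 2 M HCl, THF, rt
Reagents that add atoms: benzyl bromide, BrCc1ccccc1; water, O
Why: Williamson etherification of the phenol followed by acid hydrolysis of the dimethyl acetal, both routine and compatible with the aryl bromide.

Step 4
Reactants: 6 5-(benzyloxy)-2-bromo-3-methoxybenzaldehyde
Product: 8 2-[5-(benzyloxy)-2-bromo-3-methoxyphenyl]acetaldehyde, via enol ether 7 (not isolated)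
Conditions: Ph3P(CH2OMe)Cl, KOtBu, THF, 0 °C to rt; then 2 M HCl, THF, rt
Reagents that add atoms: (methoxymethyl)triphenylphosphonium chloride, COC[P+](c1ccccc1)(c1ccccc1)c1ccccc1.[Cl-]; water, O
Why: Wittig methoxymethylenation of the non-enolisable aldehyde and hydrolysis of the enol ether is the standard one-carbon homologation to an arylacetaldehyde.

Step 5
Reactants: 8 2-[5-(benzyloxy)-2-bromo-3-methoxyphenyl]acetaldehyde
Product: 10 2-[5-(benzyloxy)-2-bromo-3-methoxyphenyl]prop-2-enal, via Mannich base 9 (not isolated)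
Conditions: N,N-dimethylmethyleneiminium iodide (1.5 equiv), Et3N, CH2Cl2, rt
Reagents that add atoms: N,N-dimethylmethyleneiminium iodide, C=[N+](C)C.[I-]
Why: Mannich reaction of the enolisable arylacetaldehyde followed by base-induced β-elimination of dimethylamine is the usual α-methylenation to a 2-arylacrolein, and the ortho bromine should slow its dimerisation (10 is used at once).

Step 6
Reactants: 10 2-[5-(benzyloxy)-2-bromo-3-methoxyphenyl]prop-2-enal; 11 resorcinol
Product: 14 (3R)-3-[5-(benzyloxy)-2-bromo-3-methoxyphenyl]chroman-7-ol, via hydroxy aldehyde 12 (not isolated), via lactol 13 (not isolated)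
Conditions: (S)-N1,N1-diethyl-3,3-dimethylbutane-1,2-diamine·TfOH (20 mol %), 11 (3 equiv), CH2Cl2/i-PrOH, 0 °C, slow addition of 10; dilute HCl and water washes, dry, concentrate; then crude 13, Et3SiH (4 equiv), BF3·OEt2 (2 equiv), CH2Cl2, −78 to −40 °C
Reagents that add atoms: none
Why: Proposed new method: the primary amine of the catalyst condenses with 10 to an iminium ion, C4 of resorcinol (ortho to one hydroxyl, para to the other) adds to the unhindered terminal CH2 in a Friedel–Crafts conjugate addition, the resulting α-aryl enamine is protonated by the catalyst's own ammonium N–H, hydrolysis releases aldehyde 12, the neighbouring phenol captures it as lactol 13, and the washed crude lactol is reduced at once by ionic hydrogenation through its cyclic oxocarbenium ion, which keeps the new O1–C2 bond. The closest known reaction types are the amine-catalysed Friedel–Crafts alkylation/hemiacetalisation of electron-rich phenols and naphthols with enals to chroman-2-ols and the primary-amine-catalysed conjugate addition of arenes and thiols to α-substituted acroleins with enantioselective enamine protonation; their combination on a 2-arylacrolein and a phenol has not been shown, whereas the silane reduction of a lactol is standard. The C4–C4a bond forms intermolecularly and the pyran ring then closes by 6-exo-trig addition of the phenol oxygen to the aldehyde carbon (O1–C2). C3 is set by catalyst-controlled protonation of the enamine (the (S)-diamine is assumed to give 3R), the anomeric centre is uncontrolled and is erased by the reduction, and the lactol is not purified because its open aldehyde form could epimerise at C3 on silica. The step needs C- over O-alkylation, attack at C4 instead of C2 of resorcinol, mono-alkylation, a configurationally stable α-aryl aldehyde and hydride capture of the oxocarbenium ion before it can lose the C3 proton. Oxa-Michael addition is reversible, C2 is flanked by two hydroxyls and its adduct gains nothing more than the C4 adduct does, excess resorcinol suppresses a second alkylation and is washed out before the Lewis acid is added, the ortho bromine twists the aryl group out of conjugation while lactol closure withdraws the aldehyde from the amine, and excess silane at low temperature favours reduction over elimination.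

Step 7
Reactants: 14 (3R)-3-[5-(benzyloxy)-2-bromo-3-methoxyphenyl]chroman-7-ol
Product: 15 (3R)-7-(benzyloxy)-3-[5-(benzyloxy)-2-bromo-3-methoxyphenyl]chromane
Conditions: BnBr, K2CO3, DMF, rt
Reagents that add atoms: benzyl bromide, BrCc1ccccc1
Why: Williamson etherification protects the only acidic group before the organolithium step and does not touch the C3 stereocentre.

Step 8
Reactants: 15 (3R)-7-(benzyloxy)-3-[5-(benzyloxy)-2-bromo-3-methoxyphenyl]chromane; 16 4-(benzyloxy)-2-hydroxybenzaldehyde
Product: 19 [4-(benzyloxy)-2-hydroxyphenyl]{4-(benzyloxy)-2-[(3R)-7-(benzyloxy)chroman-3-yl]-6-methoxyphenyl}methanol (both carbinol epimers), via aryllithium 17 (not isolated), via sodium phenoxide 18 (not isolated)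
Conditions: 16 (1.5 equiv) and NaH (1.5 equiv), THF, 0 °C; separately 15, n-BuLi (1.05 equiv), THF, −78 °C; phenoxide solution added at −78 °C, then to 0 °C; aq. NH4Cl; product used crude
Reagents that add atoms: n-butyllithium, [Li]CCCC (lithium of intermediate 17 only); sodium hydride, [Na+].[H-] (sodium of intermediate 18 only)
Why: Bromine–lithium exchange at −78 °C is faster than any deprotonation, and 1,2-addition of the aryllithium to the pre-formed phenoxide of the salicylaldehyde gives the o-hydroxybenzhydrol directly; the new carbinol centre is lost in step 12, so its configuration does not matter.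

Step 9
Reactants: 20 2,6-dimethoxyphenol
Product: 21 2-(benzyloxy)-1,3-dimethoxybenzene
Conditions: BnBr, K2CO3, DMF, rt
Reagents that add atoms: benzyl bromide, BrCc1ccccc1
Why: Williamson etherification of the phenol.

Step 10
Reactants: 21 2-(benzyloxy)-1,3-dimethoxybenzene
Product: 23 3-(benzyloxy)-2,4-dimethoxybenzaldehyde, via iminium salt 22 (not isolated)
Conditions: POCl3, DMF, 0 to 70 °C; then H2O, 0 °C to rt
Reagents that add atoms: N,N-dimethylformamide, CN(C)C=O; phosphoryl chloride, O=P(Cl)(Cl)Cl (chloride of intermediate 22 only); water, O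
Why: Vilsmeier–Haack formylation of a 1,2,3-trialkoxybenzene goes to C4, ortho to one outer methoxy group and para to the other, because the twisted central ether does not activate C5.

Step 11
Reactants: 23 3-(benzyloxy)-2,4-dimethoxybenzaldehyde
Product: 25 2-[3-(benzyloxy)-2,4-dimethoxyphenyl]acetaldehyde, via enol ether 24 (not isolated)
Conditions: Ph3P(CH2OMe)Cl, KOtBu, THF, 0 °C to rt; then 2 M HCl, THF, rt
Reagents that add atoms: (methoxymethyl)triphenylphosphonium chloride, COC[P+](c1ccccc1)(c1ccccc1)c1ccccc1.[Cl-]; water, O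
Why: Wittig methoxymethylenation and enol ether hydrolysis, as in step 4.

Step 12
Reactants: 19 [4-(benzyloxy)-2-hydroxyphenyl]{4-(benzyloxy)-2-[(3R)-7-(benzyloxy)chroman-3-yl]-6-methoxyphenyl}methanol; 25 2-[3-(benzyloxy)-2,4-dimethoxyphenyl]acetaldehyde
Product: 27 (3R,4S)-7-(benzyloxy)-4-{4-(benzyloxy)-2-[(3R)-7-(benzyloxy)chroman-3-yl]-6-methoxyphenyl}-3-[3-(benzyloxy)-2,4-dimethoxyphenyl]chroman-2-ol (anomer mixture), via o-quinone methide 26 (not isolated)
Conditions: 25 (2.5 equiv), (R)-α,α-diphenylprolinol trimethylsilyl ether (20 mol %), PhCO2H (20 mol %), CHCl3, rt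
Reagents that add atoms: none
Why: Enamine-catalysed Michael addition to an o-quinone methide generated in situ, followed by hemiacetalisation (formal [4+2] annulation): the weak acid ionises the doubly para-alkoxy-stabilised benzhydrol to 26 with loss of water, the (R)-catalyst shields one face of the enamine of 25 and so sets C3, the endo-type approach places the C4 aryl trans to the C3 aryl, and the trans arrangement is also the thermodynamic one because C3 can epimerise through the open aldehyde.

Step 13
Reactants: 27 (3R,4S)-7-(benzyloxy)-4-{4-(benzyloxy)-2-[(3R)-7-(benzyloxy)chroman-3-yl]-6-methoxyphenyl}-3-[3-(benzyloxy)-2,4-dimethoxyphenyl]chroman-2-ol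
Product: 28 (3R,4S)-7-(benzyloxy)-4-{4-(benzyloxy)-2-[(3R)-7-(benzyloxy)chroman-3-yl]-6-methoxyphenyl}-3-[3-(benzyloxy)-2,4-dimethoxyphenyl]chromane
Conditions: Et3SiH (5 equiv), BF3·OEt2, CH2Cl2, −78 to −30 °C
Reagents that add atoms: none
Why: Ionic hydrogenation of the lactol via its oxocarbenium ion, as in the second stage of step 6; benzyl ethers and the diarylmethine C4 are inert under these conditions.

Step 14
Reactants: 28 (3R,4S)-7-(benzyloxy)-4-{4-(benzyloxy)-2-[(3R)-7-(benzyloxy)chroman-3-yl]-6-methoxyphenyl}-3-[3-(benzyloxy)-2,4-dimethoxyphenyl]chromane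
Product: 29 (3R,4S)-4-{4-hydroxy-2-[(3R)-7-hydroxychroman-3-yl]-6-methoxyphenyl}-3-(3-hydroxy-2,4-dimethoxyphenyl)chroman-7-ol (CNP0305801.1)
Conditions: H2 (1 atm), 10% Pd/C, THF/MeOH, rt
Reagents that add atoms: none
Why: Hydrogenolysis removes all four benzyl ethers in one step, while the methyl ethers, the chromane C–O bonds and the three benzylic stereocentres (no benzylic heteroatom) are not affected.

**Compound list**

1 | 2-bromo-3-methoxybenzaldehyde | COc1cccc(C=O)c1Br | starting material
2 | 2-bromo-1-(dimethoxymethyl)-3-methoxybenzene | COc1cccc(C(OC)OC)c1Br | intermediate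
3 | 2-[4-bromo-3-(dimethoxymethyl)-5-methoxyphenyl]-4,4,5,5-tetramethyl-1,3,2-dioxaborolane | COc1cc(B2OC(C)(C)C(C)(C)O2)cc(C(OC)OC)c1Br | intermediate (not isolated)
4 | 4-bromo-3-(dimethoxymethyl)-5-methoxyphenol | COc1cc(O)cc(C(OC)OC)c1Br | intermediate
5 | 5-(benzyloxy)-2-bromo-1-(dimethoxymethyl)-3-methoxybenzene | COc1cc(OCc2ccccc2)cc(C(OC)OC)c1Br | intermediate (not isolated)
6 | 5-(benzyloxy)-2-bromo-3-methoxybenzaldehyde | COc1cc(OCc2ccccc2)cc(C=O)c1Br | intermediate
7 | 5-(benzyloxy)-2-bromo-1-methoxy-3-(2-methoxyethenyl)benzene (E/Z mixture) | COC=Cc1cc(OCc2ccccc2)cc(OC)c1Br | intermediate (not isolated)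
8 | 2-[5-(benzyloxy)-2-bromo-3-methoxyphenyl]acetaldehyde | O=CCc1cc(OCc2ccccc2)cc(OC)c1Br | intermediate
9 | 2-[5-(benzyloxy)-2-bromo-3-methoxyphenyl]-3-(dimethylamino)propanal (racemic Mannich base) | CN(C)CC(C=O)c1cc(OCc2ccccc2)cc(OC)c1Br | intermediate (not isolated)
10 | 2-[5-(benzyloxy)-2-bromo-3-methoxyphenyl]prop-2-enal | C=C(C=O)c1cc(OCc2ccccc2)cc(OC)c1Br | intermediate
11 | resorcinol | Oc1cccc(O)c1 | starting material
12 | (2R)-2-[5-(benzyloxy)-2-bromo-3-methoxyphenyl]-3-(2,4-dihydroxyphenyl)propanal | COc1cc(OCc2ccccc2)cc([C@@H](Cc2ccc(O)cc2O)C=O)c1Br | intermediate (not isolated)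
13 | (3R)-3-[5-(benzyloxy)-2-bromo-3-methoxyphenyl]chromane-2,7-diol (anomer mixture) | COc1cc(OCc2ccccc2)cc([C@@H]2C(O)Oc3cc(O)ccc3C2)c1Br | intermediate (not isolated)
14 | (3R)-3-[5-(benzyloxy)-2-bromo-3-methoxyphenyl]chroman-7-ol | COc1cc(OCc2ccccc2)cc([C@@H]2COc3cc(O)ccc3C2)c1Br | intermediate
15 | (3R)-7-(benzyloxy)-3-[5-(benzyloxy)-2-bromo-3-methoxyphenyl]chromane | COc1cc(OCc2ccccc2)cc([C@@H]2COc3cc(OCc4ccccc4)ccc3C2)c1Br | intermediate
16 | 4-(benzyloxy)-2-hydroxybenzaldehyde | O=Cc1ccc(OCc2ccccc2)cc1O | starting material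
17 | {4-(benzyloxy)-2-[(3R)-7-(benzyloxy)chroman-3-yl]-6-methoxyphenyl}lithium | [Li]c1c(OC)cc(OCc2ccccc2)cc1[C@@H]1COc2cc(OCc3ccccc3)ccc2C1 | intermediate (not isolated)
18 | sodium 5-(benzyloxy)-2-formylphenoxide | [Na+].[O-]c1cc(OCc2ccccc2)ccc1C=O | intermediate (not isolated)
19 | [4-(benzyloxy)-2-hydroxyphenyl]{4-(benzyloxy)-2-[(3R)-7-(benzyloxy)chroman-3-yl]-6-methoxyphenyl}methanol (both carbinol epimers) | COc1cc(OCc2ccccc2)cc([C@@H]2COc3cc(OCc4ccccc4)ccc3C2)c1C(O)c1ccc(OCc2ccccc2)cc1O | intermediate
20 | 2,6-dimethoxyphenol | COc1cccc(OC)c1O | starting material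
21 | 2-(benzyloxy)-1,3-dimethoxybenzene | COc1cccc(OC)c1OCc1ccccc1 | intermediate
22 | N-{[3-(benzyloxy)-2,4-dimethoxyphenyl]methylidene}-N-methylmethanaminium chloride | COc1ccc(C=[N+](C)C)c(OC)c1OCc1ccccc1.[Cl-] | intermediate (not isolated)
23 | 3-(benzyloxy)-2,4-dimethoxybenzaldehyde | COc1ccc(C=O)c(OC)c1OCc1ccccc1 | intermediate
24 | 2-(benzyloxy)-1,3-dimethoxy-4-(2-methoxyethenyl)benzene (E/Z mixture) | COC=Cc1ccc(OC)c(OCc2ccccc2)c1OC | intermediate (not isolated)
25 | 2-[3-(benzyloxy)-2,4-dimethoxyphenyl]acetaldehyde | COc1ccc(CC=O)c(OC)c1OCc1ccccc1 | intermediate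
26 | 3-(benzyloxy)-6-({4-(benzyloxy)-2-[(3R)-7-(benzyloxy)chroman-3-yl]-6-methoxyphenyl}methylidene)cyclohexa-2,4-dien-1-one | O=C1C=C(OCc2ccccc2)C=CC1=Cc1c(OC)cc(OCc2ccccc2)cc1[C@@H]1COc2cc(OCc3ccccc3)ccc2C1 | intermediate (not isolated)
27 | (3R,4S)-7-(benzyloxy)-4-{4-(benzyloxy)-2-[(3R)-7-(benzyloxy)chroman-3-yl]-6-methoxyphenyl}-3-[3-(benzyloxy)-2,4-dimethoxyphenyl]chroman-2-ol (anomer mixture) | COc1ccc([C@@H]2C(O)Oc3cc(OCc4ccccc4)ccc3[C@H]2c2c(OC)cc(OCc3ccccc3)cc2[C@@H]2COc3cc(OCc4ccccc4)ccc3C2)c(OC)c1OCc1ccccc1 | intermediate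
28 | (3R,4S)-7-(benzyloxy)-4-{4-(benzyloxy)-2-[(3R)-7-(benzyloxy)chroman-3-yl]-6-methoxyphenyl}-3-[3-(benzyloxy)-2,4-dimethoxyphenyl]chromane | COc1ccc([C@@H]2COc3cc(OCc4ccccc4)ccc3[C@H]2c2c(OC)cc(OCc3ccccc3)cc2[C@@H]2COc3cc(OCc4ccccc4)ccc3C2)c(OC)c1OCc1ccccc1 | intermediate
29 | (3R,4S)-4-{4-hydroxy-2-[(3R)-7-hydroxychroman-3-yl]-6-methoxyphenyl}-3-(3-hydroxy-2,4-dimethoxyphenyl)chroman-7-ol | COc1ccc([C@@H]2COc3cc(O)ccc3[C@H]2c2c(OC)cc(O)cc2[C@@H]2COc3cc(O)ccc3C2)c(OC)c1O | target

**Step count**

Total steps: 14. Longest linear sequence: 11 (steps 1–8 and 12–14; steps 9–11 prepare fragment 25).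

**Steps most likely to fail, and fallbacks**

Step 6 (Proposed new method). The enantiomeric purity at C3 may be lost because the enamine is protonated without facial control, because the ring-opened aldehyde 12 re-enters the enamine manifold, or because the oxocarbenium ion of the reduction stage loses the C3 proton; the acrolein may also oligomerise before it is alkylated. The fallback sets out from 8 (with 16) and returns at 15, using only known reaction types and avoiding the lactol altogether. Pinnick oxidation of 8 (NaClO2, NaH2PO4, 2-methyl-2-butene) should give 2-[5-(benzyloxy)-2-bromo-3-methoxyphenyl]acetic acid F1. Perkin condensation of F1 with 16 (Ac2O, Et3N, 110 °C) should give 7-(benzyloxy)-3-[5-(benzyloxy)-2-bromo-3-methoxyphenyl]-2H-chromen-2-one F2. Reduction of the lactone with diisobutylaluminium hydride should give (2Z)-3-[4-(benzyloxy)-2-hydroxyphenyl]-2-[5-(benzyloxy)-2-bromo-3-methoxyphenyl]prop-2-en-1-ol F3. Intramolecular Mitsunobu etherification (PPh3, DIAD) should close it to 7-(benzyloxy)-3-[5-(benzyloxy)-2-bromo-3-methoxyphenyl]-2H-chromene F4. Asymmetric hydrogenation of this trisubstituted 3-aryl-2H-chromene with [Ir(cod)(L)]BArF (L = chiral phosphine–oxazoline, enantiomer chosen for 3R; H2, CH2Cl2) would then set C3 and deliver 15 directly.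

Step 12. Attack of the enamine on the hindered o-quinone methide may be slow and poorly face-selective, so that self-condensation of 25 or a mismatched combination with the existing stereocentre takes over. The fallback sets out from 19 and 25 and returns at 28; it gives up catalyst control and uses the enantiopure lower stereocentre for a separation instead. With an achiral, small secondary amine (pyrrolidine, PhCO2H) the annulation should give both 3,4-trans lactols, 27 and its upper-ring diastereomer (3S,4R)-7-(benzyloxy)-4-{4-(benzyloxy)-2-[(3R)-7-(benzyloxy)chroman-3-yl]-6-methoxyphenyl}-3-[3-(benzyloxy)-2,4-dimethoxyphenyl]chroman-2-ol F5. Reduction of the mixture with Et3SiH and BF3·OEt2 as in step 13 would give 28 together with the diastereomeric (3S,4R)-7-(benzyloxy)-4-{4-(benzyloxy)-2-[(3R)-7-(benzyloxy)chroman-3-yl]-6-methoxyphenyl}-3-[3-(benzyloxy)-2,4-dimethoxyphenyl]chromane F6. These two are diastereomers, not enantiomers, and should be separable by chromatography or crystallisation; the unwanted one is discarded.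

Step 13. The oxocarbenium ion may lose the acidic C3 proton to give the 3,4-diaryl-4H-chromene, and reprotonation would scramble the 3,4-trans relationship. The fallback sets out from 27 and returns at 28, and avoids any cation at C2. NaBH4 (MeOH/CH2Cl2, −20 °C) should reduce the lactol through its open form to (2R,3S)-3-[4-(benzyloxy)-2-hydroxyphenyl]-3-{4-(benzyloxy)-2-[(3R)-7-(benzyloxy)chroman-3-yl]-6-methoxyphenyl}-2-[3-(benzyloxy)-2,4-dimethoxyphenyl]propan-1-ol F7. Intramolecular Mitsunobu etherification (PPh3, DIAD, THF) should then close the pyran ring through the only free phenol and give 28.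

**Further compounds**

F1 | step 6 | 2-[5-(benzyloxy)-2-bromo-3-methoxyphenyl]acetic acid | OC(=O)Cc1cc(OCc2ccccc2)cc(OC)c1Br
F2 | step 6 | 7-(benzyloxy)-3-[5-(benzyloxy)-2-bromo-3-methoxyphenyl]-2H-chromen-2-one | O=C1Oc2cc(OCc3ccccc3)ccc2C=C1c1cc(OCc2ccccc2)cc(OC)c1Br
F3 | step 6 | (2Z)-3-[4-(benzyloxy)-2-hydroxyphenyl]-2-[5-(benzyloxy)-2-bromo-3-methoxyphenyl]prop-2-en-1-ol | OC/C(=C\c1ccc(OCc2ccccc2)cc1O)c1cc(OCc2ccccc2)cc(OC)c1Br
F4 | step 6 | 7-(benzyloxy)-3-[5-(benzyloxy)-2-bromo-3-methoxyphenyl]-2H-chromene | COc1cc(OCc2ccccc2)cc(C2=Cc3ccc(OCc4ccccc4)cc3OC2)c1Br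
F5 | step 12 | (3S,4R)-7-(benzyloxy)-4-{4-(benzyloxy)-2-[(3R)-7-(benzyloxy)chroman-3-yl]-6-methoxyphenyl}-3-[3-(benzyloxy)-2,4-dimethoxyphenyl]chroman-2-ol | COc1ccc([C@H]2C(O)Oc3cc(OCc4ccccc4)ccc3[C@@H]2c2c(OC)cc(OCc3ccccc3)cc2[C@@H]2COc3cc(OCc4ccccc4)ccc3C2)c(OC)c1OCc1ccccc1
F6 | step 12 | (3S,4R)-7-(benzyloxy)-4-{4-(benzyloxy)-2-[(3R)-7-(benzyloxy)chroman-3-yl]-6-methoxyphenyl}-3-[3-(benzyloxy)-2,4-dimethoxyphenyl]chromane | COc1ccc([C@H]2COc3cc(OCc4ccccc4)ccc3[C@@H]2c2c(OC)cc(OCc3ccccc3)cc2[C@@H]2COc3cc(OCc4ccccc4)ccc3C2)c(OC)c1OCc1ccccc1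
F7 | step 13 | (2R,3S)-3-[4-(benzyloxy)-2-hydroxyphenyl]-3-{4-(benzyloxy)-2-[(3R)-7-(benzyloxy)chroman-3-yl]-6-methoxyphenyl}-2-[3-(benzyloxy)-2,4-dimethoxyphenyl]propan-1-ol | COc1ccc([C@H](CO)[C@@H](c2ccc(OCc3ccccc3)cc2O)c2c(OC)cc(OCc3ccccc3)cc2[C@@H]2COc3cc(OCc4ccccc4)ccc3C2)c(OC)c1OCc1ccccc1
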